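**Retrosynthetic overview**
1. Ring B (cycloheptenone) is made last by ring expansion: a radical 1,2-acyl shift moves ketone carbon C6 from the spiro carbon C11 to C5, turning a spiro[5.5] cyclohexanone into the cis-fused 6-7 system.
2. Ring A is first built spiro at C11 by Diels–Alder of alkylidene ketone 14 (tricycle 12 + methacrolein) with an ester-bearing Danishefsky-type diene 18 (from methyl acetoacetate); a thioether at C10 blocks vinyl migration and later leaves as PhS•.
3. Tricycle 12 (ring C + lactone + six-membered pre-ring B) comes from an ester-tethered intramolecular Diels–Alder of a propiolate onto a 2-ethoxydiene.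
4. Ring C is (R)-4-silyloxycyclopentenone: C13 is bought, C15 is set by MeMgBr, C7/C8 by the tethered cycloaddition.
5. Ring order: C → lactone + six-membered pre-B → A (spiro) → B (6 → 7).

Locants used for all compounds: ring A C1(isopropenyl)–C2–C3(O)–C4(CO2Me)–C5–C11; ring B C5–C6(=O)–C7–C8–C9=C10–C11; ring C C7–C8–C13(O)–C14–C15(OH)(Me); lactone C9–C12(=O)–O–C13.

Assumption: 1 is bought enantiopure, and the cis C5/C11 ring fusion with the 9,10-alkene is taken to be the thermodynamic arrangement reached by DBU equilibration.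

**Step 1**
Reactants: 1 (R)-4-[(tert-butyldimethylsilyl)oxy]cyclopent-2-en-1-one
Product: 2 (4R)-4-[(tert-butyldimethylsilyl)oxy]-2-iodocyclopent-2-en-1-one
Conditions: I2, pyridine, CH2Cl2, 0 °C to rt
Reagents that add atoms: iodine [I][I]
Why: Johnson α-iodination of an enone (pyridine addition, iodination, elimination) gives the 2-iodoenone without touching the C13 stereocentre.

**Step 2**
Reactants: 2 (4R)-4-[(tert-butyldimethylsilyl)oxy]-2-iodocyclopent-2-en-1-one
Product: 3 (1S,4R)-4-[(tert-butyldimethylsilyl)oxy]-2-iodo-1-methylcyclopent-2-en-1-ol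
Conditions: MeMgBr, THF, −78 °C
Reagents that add atoms: methylmagnesium bromide C[Mg]Br
Why: Grignard 1,2-addition from the face opposite the silyloxy group sets C15 with the new OH cis to the C13 oxygen; the vinyl iodide is inert to MeMgBr at this temperature.

**Step 3**
Reactants: 3 (1S,4R)-4-[(tert-butyldimethylsilyl)oxy]-2-iodo-1-methylcyclopent-2-en-1-ol; 4 ethyl vinyl ether
Product: 8 (1R,3S)-4-(1-ethoxyethenyl)-3-methylcyclopent-4-ene-1,3-diol, via (1-ethoxyvinyl)lithium 5 (not isolated), via chloro(1-ethoxyvinyl)zinc 6 (not isolated), via silyl ether diene 7 (not isolated)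
Conditions: 4, t-BuLi, THF, −78 to 0 °C; ZnCl2; 3, Pd(PPh3)4 (5 mol %), rt; then TBAF, rt
Reagents that add atoms: none
Why: Negishi coupling of the vinyl iodide with the zinc reagent from α-lithiated ethyl vinyl ether installs the masked acetyl group as a 2-ethoxydiene, and fluoride then frees the secondary alcohol in the same flask; no stereocentre is touched.

**Step 4**
Reactants: 8 (1R,3S)-4-(1-ethoxyethenyl)-3-methylcyclopent-4-ene-1,3-diol; 9 propiolic acid
Product: 10 (1R,4S)-3-(1-ethoxyethenyl)-4-hydroxy-4-methylcyclopent-2-en-1-yl prop-2-ynoate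
Conditions: DCC, DMAP (5 mol %), CH2Cl2, −20 °C
Reagents that add atoms: none
Why: Steglich esterification acylates the secondary allylic alcohol and leaves the tertiary one alone; low temperature and prior activation of the acid protect the enol ether.

**Step 5**
Reactants: 10 (1R,4S)-3-(1-ethoxyethenyl)-4-hydroxy-4-methylcyclopent-2-en-1-yl prop-2-ynoate
Product: 12 tricyclic keto lactone, via enol ether cycloadduct 11 (not isolated)
Conditions: toluene (0.01 M), BHT, 100 °C, degassed; then 0.5 M HCl, THF, 0 °C
Reagents that add atoms: water O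
Why: Intramolecular Diels–Alder of the propiolate with the electron-rich 2-ethoxydiene (diene CH2 bonds to the alkyne CH) forms the lactone and the six-membered ring, the three-atom ester tether forcing the new C8–C9 bond cis to O13 (sets C8); enol ether hydrolysis gives the C6 ketone and protonates C7 to the cis-fused ring junction (sets C7).

**Step 6**
Reactants: 12 tricyclic keto lactone; 13 methacrolein
Product: 14 (E)-C11-(2-methylprop-2-enylidene) keto lactone
Conditions: LiHMDS (2.2 equiv), THF, −78 °C; 13; warm to 0 °C; AcOH quench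
Reagents that add atoms: none
Why: Aldol condensation at the C11 methylene (activated by the ketone and the vinylogous lactone): the alkoxide/dienolate dianion adds 1,2 to methacrolein and the aldolate loses hydroxide on warming, giving the (E)-alkylidene with isopropenyl anti to the C6 carbonyl.

**Step 7**
Reactants: 15 methyl acetoacetate; 16 trimethyl orthoformate
Product: 17 methyl (2Z)-2-(methoxymethylidene)-3-oxobutanoate
Conditions: Ac2O, 130 °C
Reagents that add atoms: none
Why: Orthoformate condensation at the active methylene (alkoxymethylenation), with acetic anhydride trapping the methanol.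

**Step 8**
Reactants: 17 methyl (2Z)-2-(methoxymethylidene)-3-oxobutanoate
Product: 18 methyl (2Z)-3-[(tert-butyldimethylsilyl)oxy]-2-(methoxymethylidene)but-3-enoate
Conditions: TBSOTf, Et3N, CH2Cl2, 0 °C
Reagents that add atoms: tert-butyldimethylsilyl triflate CC(C)(C)[Si](C)(C)OS(=O)(=O)C(F)(F)F
Why: Soft enolisation of the only enolisable position (the methyl ketone) gives a 1-methoxy-3-silyloxy diene of the Danishefsky type carrying the ester.

**Step 9**
Reactants: 14 (E)-C11-(2-methylprop-2-enylidene) keto lactone; 18 methyl (2Z)-3-[(tert-butyldimethylsilyl)oxy]-2-(methoxymethylidene)but-3-enoate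
Product: 21 spiro enone ester sulfide, via methoxy cycloadduct 19 (not isolated), via sulfide cycloadduct 20 (not isolated)
Conditions: 18 (2 equiv), ZnCl2 (20 mol %), CH2Cl2, −20 °C to rt; then PhSH (1.1 equiv), Et3N (0.3 equiv), 0 °C; then TFA, CH2Cl2, −20 °C
Reagents that add atoms: benzenethiol Sc1ccccc1
Why: Diels–Alder with normal Danishefsky regiochemistry (silyl enol ether CH2 to the enone β-carbon C1, methoxy carbon to C11) from the face opposite ring C/lactone puts C5 on the H7/H8 face, and the (E)-geometry puts isopropenyl anti to C6 (sets C1 and spiro C11); thia-Michael addition at C10 (safe now that C11 is quaternary) removes the vinyl group that would otherwise migrate in step 10; acid then unmasks the C4=C5 alkylidene β-keto ester.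

**Step 10**
Reactants: 21 spiro enone ester sulfide
Product: 23 target CNP0268969.1, via deconjugated lactone 22 (not isolated)
Conditions: SmI2 (2.5 equiv, titrated), THF, −78 to −40 °C, no proton source; aq NH4Cl; then DBU (0.2 equiv), CH2Cl2, 0 °C
Reagents that add atoms: none
Why: Proposed new method: single-electron reduction of the alkylidene β-keto ester by SmI2 puts spin on C5, 3-exo attack on the neighbouring C6 ketone and β-scission of C6–C11 (a Dowd–Beckwith-type 1,2-acyl shift, suprafacial, so H5 ends on the H7/H8 face) converts the spiro[5.5] unit into the fused 6-7 skeleton, and the C11 radical irreversibly expels PhS• from C10 to give the C10=C11 alkene 22 (the second SmI2 reduces PhS•); DBU then moves the alkene into conjugation and sets C11–H under thermodynamic control (cis fusion, isopropenyl trans to C10); closest known chemistry is the tin hydride Dowd–Beckwith ring expansion of α-halomethyl β-keto esters and SmI2 reduction of alkylidene 1,3-dicarbonyls, while the enone-reduction trigger, the spiro-to-fused topology and the β-thio terminus are new.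

**Compound list**
1 | (R)-4-[(tert-butyldimethylsilyl)oxy]cyclopent-2-en-1-one | O=C1C=C[C@H](O[Si](C)(C)C(C)(C)C)C1 | starting material
2 | (4R)-4-[(tert-butyldimethylsilyl)oxy]-2-iodocyclopent-2-en-1-one | O=C1C(I)=C[C@H](O[Si](C)(C)C(C)(C)C)C1 | intermediate
3 | (1S,4R)-4-[(tert-butyldimethylsilyl)oxy]-2-iodo-1-methylcyclopent-2-en-1-ol | C[C@]1(O)C[C@@H](O[Si](C)(C)C(C)(C)C)C=C1I | intermediate
4 | ethyl vinyl ether | C=COCC | starting material
5 | (1-ethoxyvinyl)lithium | [Li]C(=C)OCC | intermediate (not isolated)
6 | chloro(1-ethoxyvinyl)zinc | Cl[Zn]C(=C)OCC | intermediate (not isolated)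
7 | (1S,4R)-4-[(tert-butyldimethylsilyl)oxy]-2-(1-ethoxyethenyl)-1-methylcyclopent-2-en-1-ol | C[C@]1(O)C[C@@H](O[Si](C)(C)C(C)(C)C)C=C1C(=C)OCC | intermediate (not isolated)
8 | (1R,3S)-4-(1-ethoxyethenyl)-3-methylcyclopent-4-ene-1,3-diol | C[C@]1(O)C[C@@H](O)C=C1C(=C)OCC | intermediate
9 | propiolic acid | C#CC(=O)O | starting material
10 | (1R,4S)-3-(1-ethoxyethenyl)-4-hydroxy-4-methylcyclopent-2-en-1-yl prop-2-ynoate | C[C@]1(O)C[C@@H](OC(=O)C#C)C=C1C(=C)OCC | intermediate
11 | enol ether cycloadduct: C6(OEt)=C7 enol ether, C9=C10 enoate, lactone cis-fused at C8/C13, 15-OH cis to O13 | CCOC1=C2[C@@H]3C(=CC1)C(=O)O[C@@H]3C[C@]2(C)O | intermediate (not isolated)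
12 | tricyclic keto lactone: ring C + lactone + six-membered pre-ring B (C6 ketone, C11H2, C9=C10); H7/H8 cis, 15-OH cis to O13 and to C6 | O=C1[C@@H]2[C@@H]3C(=CC1)C(=O)O[C@@H]3C[C@]2(C)O | intermediate
13 | methacrolein | CC(=C)C=O | starting material
14 | (E)-C11-(2-methylprop-2-enylidene) derivative of 12 (isopropenyl anti to C6=O) | O=C1[C@@H]2[C@@H]3C(=C/C1=C\C(C)=C)C(=O)O[C@@H]3C[C@]2(C)O | intermediate
15 | methyl acetoacetate | CC(=O)CC(=O)OC | starting material
16 | trimethyl orthoformate | COC(OC)OC | starting material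
17 | methyl (2Z)-2-(methoxymethylidene)-3-oxobutanoate | CC(=O)/C(C(=O)OC)=C/OC | intermediate
18 | methyl (2Z)-3-[(tert-butyldimethylsilyl)oxy]-2-(methoxymethylidene)but-3-enoate | C=C(O[Si](C)(C)C(C)(C)C)/C(C(=O)OC)=C/OC | intermediate
19 | methoxy cycloadduct: ring A spiro at C11, C3(OTBS)=C4 silyl enol ether, 5-OMe (both C5 epimers), C9=C10 retained | C=C(C)[C@@H]1CC(O[Si](C)(C)C(C)(C)C)=C(C(=O)OC)C(OC)[C@@]12C(=O)[C@@H]3[C@@H]4C(=C2)C(=O)O[C@@H]4C[C@]3(C)O | intermediate (not isolated)
20 | sulfide cycloadduct: 19 with PhS on C10 and H on C9 (C5/C9/C10 epimer mixture) | C=C(C)[C@@H]1CC(O[Si](C)(C)C(C)(C)C)=C(C(=O)OC)C(OC)[C@@]12C(=O)[C@@H]3[C@@H]4C(C2Sc5ccccc5)C(=O)O[C@@H]4C[C@]3(C)O | intermediate (not isolated)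
21 | spiro enone ester sulfide: ring A = 4-carbomethoxycyclohex-4-en-3-one spiro at C11 (C5 arm on the H7/H8 face, C1 arm on the lactone face, isopropenyl anti to C6), 10-SPh (C9/C10 epimer mixture, both centres erased in step 10) | C=C(C)[C@@H]1CC(=O)C(C(=O)OC)=C[C@@]12C(=O)[C@@H]3[C@@H]4C(C2Sc5ccccc5)C(=O)O[C@@H]4C[C@]3(C)O | intermediate
22 | deconjugated ring-expanded lactone: target skeleton with C10=C11 alkene and H on C9 (C9 epimers) | C=C(C)[C@@H]1CC(O)=C(C(=O)OC)[C@H]2C(=O)[C@@H]3[C@@H]4C(C=C21)C(=O)O[C@@H]4C[C@]3(C)O | intermediate (not isolated)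
23 | CNP0268969.1: methyl (1R,5S,7R,8R,11S,13R,15S)-3,15-dihydroxy-15-methyl-6,12-dioxo-1-(prop-1-en-2-yl) tetracyclic enol ester lactone (locants above) | C=C(C)[C@@H]1CC(O)=C(C(=O)OC)[C@H]2C(=O)[C@@H]3[C@@H]4C(=C[C@H]21)C(=O)O[C@@H]4C[C@]3(C)O | target

**Step count**
Total steps: 10. Longest linear sequence: 8 (steps 1–6, 9, 10); steps 7–8 form the diene branch.

**Steps most likely to fail**

Step 6 (aldol condensation). Risks are Michael addition to methacrolein, retro-aldol at C15 and polymerisation of the cross-conjugated product. Fallback: from 12, heating with DMF dimethyl acetal (toluene, 60 °C) gives the C11-dimethylaminomethylidene ketone F1. Isopropenylmagnesium bromide with CuBr·SMe2 (THF, −40 °C) then replaces the amino group by conjugate addition–elimination and returns to the route at 14.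

Step 9 (spiro Diels–Alder and thiol blocking). Risks are a sluggish cycloaddition at the trisubstituted enone, Lewis-acid-induced stepwise 1,6-addition at the isopropenyl terminus, and a slow thia-Michael next to the quaternary centre. Fallback: from 15, DMF dimethyl acetal gives methyl 2-[(dimethylamino)methylidene]-3-oxobutanoate F2. KHMDS/TBSCl converts it into the amino siloxy diene F3 (Rawal type), which adds to 14 thermally without Lewis acid (toluene, 40 °C) to give the amino cycloadduct F4. PhSH gives the amino sulfide cycloadduct F5, and HF·pyridine (MeCN, 0 °C) removes the silyl group and dimethylamine to come back at 21.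

Step 10 (new ring expansion). Risks are plain reduction of the C4=C5 bond, ketone reduction, or no 3-exo attack from the stabilised radical anion. Fallback with known chemistry: from 21, PhSeH (PhSeSePh, NaBH4, EtOH, 0 °C) adds to C5 to give the selenide F6. Bu3SnH/AIBN (benzene, 80 °C, slow addition) then runs the classical tin hydride Dowd–Beckwith 1,2-acyl shift from the localised C5 radical, with loss of PhS• from C10, and comes back to the route at 22 (then DBU to 23).

**Further compounds**
F1 | step 6 | (E)-C11-[(dimethylamino)methylidene] derivative of 12 | O=C1[C@@H]2[C@@H]3C(=C/C1=C\N(C)C)C(=O)O[C@@H]3C[C@]2(C)O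
F2 | step 9 | methyl (2Z)-2-[(dimethylamino)methylidene]-3-oxobutanoate | CC(=O)/C(C(=O)OC)=C/N(C)C
F3 | step 9 | methyl (2Z)-3-[(tert-butyldimethylsilyl)oxy]-2-[(dimethylamino)methylidene]but-3-enoate | C=C(O[Si](C)(C)C(C)(C)C)/C(C(=O)OC)=C/N(C)C
F4 | step 9 | amino cycloadduct (19 with NMe2 in place of OMe at C5) | C=C(C)[C@@H]1CC(O[Si](C)(C)C(C)(C)C)=C(C(=O)OC)C(N(C)C)[C@@]12C(=O)[C@@H]3[C@@H]4C(=C2)C(=O)O[C@@H]4C[C@]3(C)O
F5 | step 9 | amino sulfide cycloadduct (F4 with PhS on C10) | C=C(C)[C@@H]1CC(O[Si](C)(C)C(C)(C)C)=C(C(=O)OC)C(N(C)C)[C@@]12C(=O)[C@@H]3[C@@H]4C(C2Sc5ccccc5)C(=O)O[C@@H]4C[C@]3(C)O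
F6 | step 10 | C5 phenylselanyl β-keto ester (21 with PhSe on C5 and H on C4) | C=C(C)[C@@H]1CC(=O)C(C(=O)OC)C([Se]c6ccccc6)[C@@]12C(=O)[C@@H]3[C@@H]4C(C2Sc5ccccc5)C(=O)O[C@@H]4C[C@]3(C)O
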